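**Strategy.** The quinone ring (C1 carbonyl, C2 hydroxyl, C3 henicosyl, C4 carbonyl, C5 methoxy, C6–H) is cut at both of its C=C bonds, C2–C3 and C5–C6. This exposes a head-to-tail repeat, CH–C(=O)–C(–O), that occurs twice around the ring, so each half is a three-carbon α-keto ester: C6–C1–C2 is methyl pyruvate and C3–C4–C5 is methyl 2-oxotetracosanoate. A crossed double Claisen condensation joins the enolisable carbon of each half to the ester carbon of the other and closes the ring directly at the dihydroxyquinone oxidation level, with no redox step. Selective O-methylation of the unhindered C5 hydroxyl then gives the target.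

Key step: step 2

Remark: ring atoms are numbered as in 3-henicosyl-2-hydroxy-5-methoxycyclohexa-2,5-diene-1,4-dione. Compound 8 is a single compound, because its two enol tautomers are identical, and it is drawn with the hydroxyls on C2 and C5.

**Step 1**
Reactants: 1 1-bromodocosane; 2 dimethyl oxalate
Product: 4 methyl 2-oxotetracosanoate, via docosylmagnesium bromide 3 (not isolated)
Conditions: Mg, I2 (cat.), THF, 60 °C; then add to 2 (2.5 equiv), THF, −40 °C; 1 M HCl
Reagents that add atoms: none
Why: Mono-addition of a Grignard reagent to excess dialkyl oxalate at low temperature, where the chelated tetrahedral adduct should survive until the acidic quench, is the standard acylation route to α-keto esters; no stereocenter is formed.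

**Step 2**
Reactants: 4 methyl 2-oxotetracosanoate; 5 methyl pyruvate
Product: 8 2,5-dihydroxy-3-henicosylcyclohexa-2,5-diene-1,4-dione, via methyl 2,4,5-trioxoheptacosanoate 6 (not isolated), via 3-henicosylcyclohexane-1,2,4,5-tetrone 7 (not isolated)
Conditions: 4 and 5 (5 equiv) premixed, added slowly to NaOMe (excess), THF, 0 to 60 °C; then 1 M HCl
Reagents that add atoms: none
Why: Proposed new method: methoxide should convert 5 into its methyl enolate (future C6), which acylates at the ester carbonyl of 4 (future C5) and expels methoxide to give 6, held as its stabilised enolate; a second deprotonation at the chain-bearing CH2 (future C3) then lets that carbon attack the remaining ester (future C2) and close the ring to 7, whose two enolisations give the dianion of 8 without any change of oxidation level. The closest known reaction types are the base-induced head-to-tail dimerisation of butane-2,3-dione to 2,5-dimethyl-1,4-benzoquinone (double aldol condensation of two 1,2-dicarbonyl halves) and the Claisen–Dieckmann dimerisation of dialkyl succinates to succinylsuccinates; the transfer to two different α-keto esters with ester carbons as the acceptors is what is new. The six-membered ring closes in the 6-exo-trig (Dieckmann) mode. No stereocenter is formed. The step needs acylation to win over aldol addition at the ketone carbonyls and the crossed union to win over self-condensation: aldol adducts revert under alkoxide whereas the doubly deprotonated, resonance-stabilised dihydroxyquinone is an irreversible sink, 5 is used in excess, and its own condensation products are water-soluble and leave in the aqueous wash. The ring substitution pattern is fixed because each half has a single enolisable carbon and a single ester carbon.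

**Step 3**
Reactants: 8 2,5-dihydroxy-3-henicosylcyclohexa-2,5-diene-1,4-dione
Product: 9 3-henicosyl-2-hydroxy-5-methoxycyclohexa-2,5-diene-1,4-dione (the target)
Conditions: MeOH/CHCl3 (1:1), H2SO4 (cat.), 50 °C
Reagents that add atoms: methanol, CO
Why: Acid-catalysed etherification of a vinylogous carboxylic acid by addition–elimination (Fischer-type) should run under thermodynamic control, the C5 hydroxyl next to C6–H giving a planar conjugated vinylogous ester while an ether at C2 next to the henicosyl chain would be twisted out of conjugation and solvolysed back, so that C2 keeps its hydroxyl; no stereocenter is formed.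

**Compound list**
1 | 1-bromodocosane | CCCCCCCCCCCCCCCCCCCCCCBr | starting material
2 | dimethyl oxalate | COC(=O)C(=O)OC | starting material
3 | docosylmagnesium bromide | CCCCCCCCCCCCCCCCCCCCCC[Mg]Br | intermediate
4 | methyl 2-oxotetracosanoate | CCCCCCCCCCCCCCCCCCCCCCC(=O)C(=O)OC | intermediate
5 | methyl pyruvate | CC(=O)C(=O)OC | starting material
6 | methyl 2,4,5-trioxoheptacosanoate | CCCCCCCCCCCCCCCCCCCCCCC(=O)C(=O)CC(=O)C(=O)OC | intermediate
7 | 3-henicosylcyclohexane-1,2,4,5-tetrone | CCCCCCCCCCCCCCCCCCCCCC1C(=O)C(=O)CC(=O)C1=O | intermediate
8 | 2,5-dihydroxy-3-henicosylcyclohexa-2,5-diene-1,4-dione | CCCCCCCCCCCCCCCCCCCCCC1=C(O)C(=O)C=C(O)C1=O | intermediate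
9 | 3-henicosyl-2-hydroxy-5-methoxycyclohexa-2,5-diene-1,4-dione | CCCCCCCCCCCCCCCCCCCCCC1=C(O)C(=O)C=C(OC)C1=O | target

**Totals.** Total step count: 3. Longest linear sequence: 3 steps (1 to 4 to 8 to 9).

**Steps most likely to fail**

Step 2 (proposed new method) is the riskiest. Aldol addition at the ketone carbonyls followed by lactonisation may outrun acylation, and self-condensation of either keto ester may take the place of the crossed union. The fallback uses known chemistry, sets out from 1 and comes back at 8. The bromide 1 should be oxidised to docosanoic acid F1 (NaNO2, AcOH, DMSO, 50 °C, nitrite oxidation of a primary bromide). The acid should then be coupled to didocosanoyl peroxide F2 (H2O2, DCC, CH2Cl2, 0 °C). Thermolysis of F2 in acetic acid at 90–95 °C in the presence of commercial 2,5-dihydroxy-1,4-benzoquinone should release the henicosyl radical by decarboxylation and alkylate the free quinone C–H (radical alkylation of a hydroxyquinone with a diacyl peroxide), giving 8.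

Step 3 comes next. Methylation may run on to the dimethyl ether, or the discrimination between the two hydroxyls may be incomplete. The fallback sets out from 8 and comes back at 9. Exhaustive O-methylation (Me2SO4, K2CO3, acetone, reflux) should give 3-henicosyl-2,5-dimethoxycyclohexa-2,5-diene-1,4-dione F3. Its hindered, twisted C2 methyl ether next to the alkyl chain should then be hydrolysed selectively (70% HClO4, 1,4-dioxane, room temperature), leaving the C5 methoxy group in place.

Step 1 is third. Wurtz homocoupling during formation of the waxy long-chain organomagnesium, its poor solubility at low temperature, and a second addition to the keto ester carbonyl may erode the mono-acylation. The fallback reverses the polarity, sets out from 1 and comes back at 8. Commercial ethyl 1,3-dithiane-2-carboxylate should be deprotonated (NaH, DMF/toluene, 0 °C to room temperature) and alkylated with 1 to give ethyl 2-docosyl-1,3-dithiane-2-carboxylate F4. Unmasking (MeI, CaCO3, MeCN/H2O, 50 °C) should give ethyl 2-oxotetracosanoate F5. F5 then takes the place of 4 in step 2, losing ethanol instead of methanol, and the route is rejoined at 8.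

**Further compounds**
F1 | step 2 | docosanoic acid | CCCCCCCCCCCCCCCCCCCCCC(=O)O
F2 | step 2 | didocosanoyl peroxide | CCCCCCCCCCCCCCCCCCCCCC(=O)OOC(=O)CCCCCCCCCCCCCCCCCCCCC
F3 | step 3 | 3-henicosyl-2,5-dimethoxycyclohexa-2,5-diene-1,4-dione | CCCCCCCCCCCCCCCCCCCCCC1=C(OC)C(=O)C=C(OC)C1=O
F4 | step 1 | ethyl 2-docosyl-1,3-dithiane-2-carboxylate | CCCCCCCCCCCCCCCCCCCCCCC1(SCCCS1)C(=O)OCC
F5 | step 1 | ethyl 2-oxotetracosanoate | CCCCCCCCCCCCCCCCCCCCCCC(=O)C(=O)OCC
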